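A ratio was my way into this flask: in the dawn run, G over X stopped moving from 10.0 h on, and I wanted that ratio for the new charge.

- dawn: X 2.8 M; E 66 mM (held); J 280 mM; run made earlier
- flask: X 2.0 M; E 66 mM (held); J 280 mM; time 30 h

- dawn (time / h: G / %, X / %): 3.00: 41.3, 60.9; 4.00: 54.4, 47.5; 6.00: 73.7, 26.2; 10.0: 91.6, 6.2; 15.0: 92.8, 8.1; 25.0: 90.8, 9.2; 40.0: 92.1, 7.8

(each reading ± 1 percentage point)

- the G standing at 30 h, as a percentage of the X charged
- the change that raises the amount of G at 30 h, in percent of the X charged most ("none" if none brings more than 2 percentage points) (zeta / beta / theta / none)
- amount of G at 30 h, in percent of the X charged, after theta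

- zeta: doubling the transfer coefficient of E, all else as stated
- beta: doubling the amount of J, all else as stated
- theta: doubling the saturation concentration of E, all else as stated

- at the start none of Q is dissolved
- steps under discussion: E <-> Q; X + Q + J <-> J + G

First, the summed G readings from 10.0 h on over the summed X readings gave a plateau ratio of 11.7, a reading with their scatter. Second, I took the plateau as a balance (thermodynamic control) with c_Q at its saturation value, 66 mM, E being held. One X gives one G, so I expected the same ratio for the X charged here.

The symmetric case, ratio one, makes the zero of the scale. Dividing the dawn run's saturation concentration by the plateau ratio gives 5.62 mM; this is the even point, the concentration of Q at which G and X stand level at balance. The ratio at balance is then c_Q over the even point.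

Third, the new flask at 66 mM should hold 92.1 % G. Fourth, the dawn run's early pace of 0.385 M/h would bring this in 4.78 h, shorter than 30 h, so I expected zeta and beta to gain nothing. Doubling the saturation concentration doubles c_Q at balance and gives 95.9 %.

The weak link was the low X reading at 10.0 h. Without that time, the ratio becomes 11.0 and the answer moves by 0.49 percentage points, while one reading scatters by 1 point.

The forecast gave 92 % (90.8 % to 93.2 %), chose theta, and gave 95.8 % after it (95.2 % to 96.5 %), on the ground that “this is a true equilibrium, not a stalled reaction”. My own figures differed slightly.

The flask gave 92.2 %. The best change was theta, with a gain of 3.7 points to 96.0 %, against 0 points from zeta and 0 points from beta.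

    E ⇌ Q, rate k1*(csat - [Q]) (kL = 6.30 /h)
    X + Q + J ⇌ J + G (K = 180 /M, k = 140 /M²/h)

In the flask, the crossing of E to Q and the step to G ran together at first, with Q made 1.02 times as fast as it was used up at 2.62 h. By 15.0 h, c_Q stood at 0.0660 M, 11.7 times the even point, with G at 92.2 % and X at 7.76 %, and these values stood the same at 30.0 h. The neighbour charged with 0.11 M of J had c_Q at 0.0660 M at 30.0 h, so the even point put it at 92.2 %, and it stood at 92.2 %.

The data are calculated for substances that don't exist; scatter was added.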